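The runs were computed with made-up constants; noise was put on by code.

The south run, with 1.9 mM of partner, reads 68.1% of left-handed product at 20.0 min, more than the 50.0% of the charge that was left-handed, so substrate crosses between the hands. Before I charge 1.25 mM of partner, I want to know whether that exchange keeps up or whether to hold the partner lower.

all flasks: left-handed substrate 5.0 × 10⁻⁴ M; right-handed substrate 5.0 × 10⁻⁴ M

| run | partner | remark | time |
|---|---|---|---|
| south-west | 0.84 mM | run made earlier |  |
| south | 1.9 mM | run made earlier |  |
| flask | 1.25 mM |  | 20 min |

| run | time / min | left-handed product / % | right-handed product / % | left-handed substrate / % |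
|---|---|---|---|---|
| south-west | 3.00 | 27.4 | 5.2 | 25.2 |
| south-west | 6.00 | 40.3 | 8.4 | 14.3 |
| south-west | 10.0 | 46.3 | 10.4 | 9.2 |
| south-west | 12.0 | 48.9 | 12.4 | 6.0 |
| south-west | 15.0 | 52.0 | 12.9 | 5.5 |
| south-west | 20.0 | 51.4 | 12.0 | 2.5 |
| south | 3.00 | 49.6 | 12.0 | 11.8 |
| south | 6.00 | 61.9 | 17.9 | 4.3 |
| south | 10.0 | 66.3 | 18.1 | 2.4 |
| south | 12.0 | 68.6 | 16.8 | 0.7 |
| south | 15.0 | 68.8 | 17.9 | 0 |
| south | 20.0 | 68.1 | 18.5 | 0.1 |

(readings scatter by 1 percentage point)

- left-handed product and right-handed product together, in percent of the left-handed substrate and right-handed substrate charged together, at 20 min
- excess of left-handed product over right-handed product in the product at 20 min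
- whether the exchange between left-handed substrate and right-handed substrate keeps pace with the reaction: how far the product's excess at 20 min gets from its value without exchange to its value with instant exchange (above 80% keeps pace, below 20% hardly takes part, else lags behind)

- partner is single-handed; left-handed substrate and right-handed substrate are mirror images of each other, charged as a racemate, each of them at the stated concentration
- an excess is the difference of the two amounts in percent of their sum
- an excess is below zero if the other one leads
- the handed part of partner does not stay in what it makes, so the products of the two hands are mirror images too

If both hands react first order in partner, the rate of left-handed product over the rate of right-handed product is s times c(left-handed substrate) over c(right-handed substrate), and partner and time drop out. While the two substrates stand equal, the product ratio therefore reads the selectivity factor s, which I take as 4.70, the mean of the two ratios read at 3.00 min, so a reading with their scatter.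

Instant exchange keeps them equal, giving an excess of s less one over s plus one, 64.9%. For the flask's yield I take the mean of the two runs at 20.0 min, 75.0%. Without exchange, left-handed product stops at half of what was charged together, so at that yield the excess is at most 33.3%. I take the mean of the two runs' excesses at 20.0 min, 59.7%, for the flask. That is 83.5% of the way, above 80%, so I charge 1.25 mM and expect exchange to keep pace.

The forecast gives 75%, 58.5% and lags behind, and its ends of the way differ from mine: “Without exchange, excess would be about 40%; with instant exchange, about 78%.”

The flask gives 78.5%, 60.4% and keeps pace, at 91% of the way, so it parts from the forecast on pace.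

    achiral form → decomposed reagent (k = 0.00122 /s)
    left-handed substrate ⇌ achiral form (K = 0.0331, k = 0.0296 /s)
    partner + right-handed substrate → right-handed product (k = 1.61 /M/s)
    achiral form → waste (k = 0.0102 /s)
    partner + left-handed substrate → left-handed product (k = 7.51 /M/s)
    achiral form → side product (k = 0.0429 /s)
    right-handed substrate ⇌ achiral form (K = 0.0331, k = 0.0296 /s)

At the flask's own yield, my ceiling becomes 27.4%, and s puts the flask at 88.0% of the way. The neighbour flask with 0.0050 M of partner gives 69.7% of left-handed product and 25.5% of right-handed product, a ratio of 2.73, below s. Its yield is 95.1% and its excess 46.5%, so the same reckoning places it at 69.2% of the way.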